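Compound numbers used throughout are those of the steps and of the compound list below.

## Analysis of the target

Target 25 is a linear tridepside: three separate benzene rings joined head to tail by two aryl benzoate links, with no ring fusion and no stereocentre. Ring A is a 2,4-dihydroxy-6-methylbenzoyl unit whose C5 oxygen carries an acetate. Ring B is a 2-hydroxy-6-methylbenzoyl unit acylated by ring A on its C4 oxygen. Ring C is a 2-hydroxy-6-methylbenzoic acid acylated by ring B on its C4 oxygen and ending in the free carboxyl group. The sensitive groups are the aryl acetate, which sits next to the free C4 hydroxyl of ring A and can migrate or hydrolyse, the two aryl ester links, which do not tolerate hydroxide, alkoxide or amines, and the salicylic acid terminus. The difficulty is to tell six oxygen functions apart (one acetate, four free phenols, one acid) in the presence of three esters. The endgame may therefore use only hydrogenolysis and chelation-directed Lewis-acid cleavage. The strategy rests on ring C: its carbons C3 to C6, with the C4 oxygen and the C6 methyl, are the C3 to C6 segment of pyrone 13, and C1 and C2, with carboxyl and oxygen, are the two alkyne carbons of alkoxypropiolate 21.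

## Retrosynthetic reasoning

Target 25 is traced back to its ring C methyl ether 24 by cutting the O–CH3 bond at ring C C2. This ether is ortho to the carboxyl group, so a Lewis acid can remove it through a chelate without touching the acetate or the depside links. Acid 24 in turn comes from the fully protected tridepside 23 by cutting four O–benzyl bonds (three ethers, one ester) by hydrogenolysis. Methyl is kept on this one oxygen because it arrives as an alkynyl ether, and methyl is the simple alkyl group that cannot leave an alkynyl ether by retro-ene fragmentation on heating.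

In 23 the C1–C6 and C2–C3 bonds of ring C are cut. This is the terminal and simplest ring, and the cut gives two achiral pieces: the 4-aroyloxy-2-pyrone 15, which holds rings A and B complete, and alkyne 21. The forward step is a [4+2] addition across pyrone C3 and C6 followed by decarboxylative cycloreversion. It must join pyrone C3 to the methoxy-bearing alkyne carbon. The gain is that ring C is made with its ester, its oxygen and its methyl group in one operation, after all delicate work on rings A and B is finished.

Pyrone ester 15 is cut at the ester C–O bond between the ring B carboxyl carbon and the pyrone C4 oxygen. This gives ring A–B acid 12 (activated as chloride 14) and commercial pyrone 13, and the forward reaction is a plain O-acylation of an acidic enol. Alkyne 21 is cut at the bond between the alkyne and the carboxyl carbon, giving methoxyacetylene 18 and chloroformate 19. Alkyne 18 comes from acetal 16 by twofold elimination.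

Acid 12 is cut at the A–B ester bond, with the ring B carboxyl group carried as an aldehyde. Aldehyde 8 reacts only at its C4 hydroxyl, because the C2 hydroxyl is tied up in a hydrogen bond to the formyl group. This gives 10 from ring A acid 7 (as chloride 9) without protecting ring B beforehand. The remaining phenol is then benzylated under neutral conditions (11), and the aldehyde is oxidised to the acid under conditions that spare acetate, benzyl ethers and the aryl ester.

Ring A acid 7 is cut at the acetyl–oxygen bond (phenol acid 6) and at the ester methyl group (ester 5). The acid must be freed before the acetate is put on, since no hydrolysis is possible afterwards. The C5 oxygen of 5 is traced to a C5–Br bond (3, through boronate 4), and the bromide to dibenzyl ether 2 of commercial methyl orsellinate 1. Substitution is directed to C5, para to the C2 oxygen and next to the methyl group.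

## Alternatives that were turned down

Alternative 1: Ring A would be assembled last from open-chain pieces by cutting its C1–C6, C1–C2, C3–C4 and C4–C5 bonds. The precursors are diazo keto ester A1, whose aryl group is the benzyl-protected ring B–C didepside, and silyloxyalkyne A2. On heating, A1 would undergo Wolff rearrangement to an ester-substituted vinylketene. This would add A2 in a [2+2] sense, the cyclobutenone would open in a four-electron step, and the dienylketene would close in a six-electron step to phenol A3. In A3 the C2 oxygen is silylated, the C4 hydroxyl is free and the C5 acetate is already in place.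
- For: the three ring A oxygens are differentiated by construction, the acetate comes from an enol acetate, and no regiochemistry of aromatic substitution has to be trusted. On these points it is stronger than the chosen route, which relies on a selective bromination. The benzannulation itself is also better precedented as a reaction class.
- Against: A1 combines a 2-diazo-1,3-dicarbonyl unit with a β-acetoxy enone that is itself an acyl donor. Its Wolff rearrangement needs forcing conditions and offers a competing migrating group. A1 would also have to be built on a base-labile didepside. The new C4 phenol is formed hot, next to the C5 acetate, which invites acetyl migration.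
- Comparison: the precursor is harder to reach than 15, and the risk is spread over precursor synthesis and key step alike. The chosen route puts the risk in one step and reaches its precursor by routine acylations.

Alternative 2: The central ring B would be formed by cutting its C1–C2 and C5–C6 bonds. The precursors are diene A4, a silyl ketene acetal carrying the ring A aroyloxy group, and ring C aryl but-2-ynoate A5. A Diels–Alder addition would be followed by 1,2-elimination of the methoxy group and loss of silicon, giving A6 with a free ring B C2 hydroxyl.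
- For: this is the most convergent plan, since rings A and C are joined in the ring-forming step. The orientation is the normal one for such dienes, and the cycloaddition type is close to known chemistry. It is stronger than the chosen route on convergence and on precedent.
- Against: A4 must be made by γ-deprotonation of a β-aroyloxy crotonate, whose dienolate can expel the carboxylate to give an allenoate, and this would have to be done with the ring A acetate present. The acyloxy group makes the diene less electron-rich than the usual silyloxy dienes. A but-2-ynoate is a sluggish dienophile, so temperatures would be needed at which a silyl ketene acetal hardly survives. The free C2 phenol of A6 would still need handling before hydrogenolysis.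
- Comparison: the chosen route needs no strong base after the acetate is installed, and its diene 15 is made by one acylation. The price is an extra demethylation after the key step.

Alternative 3: Ring A would be closed biomimetically by cutting its C1–C6 bond, from aryl 6-acetoxy-3,5,7-trioxooctanoate A7, which carries the protected ring B–C didepside as its ester group. Mild base would make chain carbon C2 add to the C7 ketone. Dehydration and enolisation would give A8 with ring A complete and unprotected.
- For: ring A needs no protecting groups, and A8 is one hydrogenolysis from the target. The endgame is shorter and avoids the Lewis-acid step of the chosen route.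
- Against: A7 is an aryl ester, that is an activated ester, of a polyketo acid. Attack of the C5 enol oxygen on C1 would close a 4-hydroxy-2-pyrone and expel the didepside phenoxide, a well-known competing mode. The acetoxy group lies between two ketones, where acetyl transfer and retro-Claisen cleavage are easy. The dianion chemistry needed to build such a chain does not tolerate depside esters.
- Comparison: the chosen route keeps the acetylated ring as a stable arene from the first steps and forms the least substituted ring instead.

Key step: step 12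

## Route

Remark on the chemistry: the target is achiral. The only stereocentres on the route are the two bridgeheads of the transient adduct 22, which should form as a racemate and lose both on aromatisation. Compounds 1, 8, 13, 16 and 19 are taken as purchasable.

Step 1
Reactants: 1 methyl orsellinate (methyl 2,4-dihydroxy-6-methylbenzoate)
Product: 2 methyl 2,4-bis(benzyloxy)-6-methylbenzoate
Conditions: BnBr (2.5 equiv), K2CO3, DMF, 60 °C
Reagents that add atoms: benzyl bromide, BrCc1ccccc1
Why: Williamson etherification of both phenols; the hydrogen-bonded C2 hydroxyl needs DMF and warming, and the doubly ortho-substituted methyl ester is inert to carbonate.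

Step 2
Reactants: 2 methyl 2,4-bis(benzyloxy)-6-methylbenzoate
Product: 3 methyl 4,6-bis(benzyloxy)-3-bromo-2-methylbenzoate
Conditions: NBS (1.05 equiv), MeCN, 0 °C to rt, dark
Reagents that add atoms: N-bromosuccinimide, O=C1CCC(=O)N1Br
Why: Electrophilic aromatic bromination should go to ring A C5, which is para to the C2 benzyloxy group and ortho to the C4 benzyloxy and methyl groups, rather than to C3 between two benzyloxy groups. A polar solvent without initiator suppresses benzylic bromination.

Step 3
Reactants: 3 methyl 4,6-bis(benzyloxy)-3-bromo-2-methylbenzoate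
Product: 5 methyl 4,6-bis(benzyloxy)-3-hydroxy-2-methylbenzoate, via aryl pinacol boronate 4 (not isolated)
Conditions: B2pin2, Pd2(dba)3 (2 mol%), XPhos (8 mol%), KOAc, 1,4-dioxane, 100 °C; filter; then 30% H2O2, aq. NaOH, THF, 0 °C
Reagents that add atoms: bis(pinacolato)diboron, CC1(C)OB(OC1(C)C)B1OC(C)(C)C(C)(C)O1 (boron group of 4 only); hydrogen peroxide, OO
Why: Miyaura borylation, with zerovalent palladium and a bulky biaryl phosphine for the doubly flanked bromide, followed by the boron-to-oxygen shift of the hydroperoxide adduct. The hindered ester and the benzyl ethers are inert to both stages.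

Step 4
Reactants: 5 methyl 4,6-bis(benzyloxy)-3-hydroxy-2-methylbenzoate
Product: 6 4,6-bis(benzyloxy)-3-hydroxy-2-methylbenzoic acid
Conditions: KOH (6 equiv), DMSO/H2O 4:1, 90 °C, argon; then aq. HCl, 0 °C
Reagents that add atoms: potassium hydroxide, [K+].[OH-] (oxygen of the carboxyl OH)
Why: Saponification of a doubly ortho-substituted benzoate needs hydroxide in wet DMSO with heating. The C5 phenoxide is meta to the ester carbon and does not deactivate it by resonance, and argon keeps the electron-rich phenoxide from autoxidation.

Step 5
Reactants: 6 4,6-bis(benzyloxy)-3-hydroxy-2-methylbenzoic acid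
Product: 7 3-acetoxy-4,6-bis(benzyloxy)-2-methylbenzoic acid
Conditions: Ac2O (3 equiv), pyridine, DMAP (5 mol%), rt; then H2O/THF, rt; dilute HCl wash
Reagents that add atoms: acetic anhydride, CC(=O)OC(C)=O
Why: O-Acetylation of the only phenol. Any mixed anhydride formed at the carboxyl group is cleaved at its unhindered acetyl carbonyl in the aqueous quench, which returns the free acid.

Step 6
Reactants: 7 3-acetoxy-4,6-bis(benzyloxy)-2-methylbenzoic acid; 8 2,4-dihydroxy-6-methylbenzaldehyde
Product: 10 4-formyl-3-hydroxy-5-methylphenyl 3-acetoxy-4,6-bis(benzyloxy)-2-methylbenzoate, via ring A acid chloride 9 (not isolated)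
Conditions: (COCl)2, DMF (cat.), CH2Cl2, 0 °C to rt, evaporate; then 8 (1.1 equiv), Et3N (1.2 equiv), CH2Cl2, −20 to 0 °C
Reagents that add atoms: oxalyl chloride, O=C(Cl)C(Cl)=O (chlorine of 9 only)
Why: Acid chloride formation through the Vilsmeier reagent, then phenol acylation. The C4 hydroxyl of 8 is the more acidic and is free, whereas the C2 hydroxyl is locked in a hydrogen bond to the formyl group. No acyl-transfer catalyst is used, so the aryl acetate is not redistributed.

Step 7
Reactants: 10 4-formyl-3-hydroxy-5-methylphenyl 3-acetoxy-4,6-bis(benzyloxy)-2-methylbenzoate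
Product: 11 3-(benzyloxy)-4-formyl-5-methylphenyl 3-acetoxy-4,6-bis(benzyloxy)-2-methylbenzoate
Conditions: BnOH, PPh3, DIAD, THF, 0 °C to rt
Reagents that add atoms: benzyl alcohol, OCc1ccccc1
Why: Mitsunobu etherification of a salicylaldehyde-type phenol, which is acidic enough for the betaine. The conditions are neutral, so the acetate and the depside ester are spared.

Step 8
Reactants: 11 3-(benzyloxy)-4-formyl-5-methylphenyl 3-acetoxy-4,6-bis(benzyloxy)-2-methylbenzoate
Product: 12 4-{[3-acetoxy-4,6-bis(benzyloxy)-2-methylbenzoyl]oxy}-2-(benzyloxy)-6-methylbenzoic acid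
Conditions: NaClO2, NaH2PO4, 2-methyl-2-butene, t-BuOH/THF/H2O, 0 °C to rt
Reagents that add atoms: sodium chlorite, [Na+].[O-]Cl=O
Why: Pinnick oxidation of the hindered aryl aldehyde. The alkene scavenges hypochlorous acid, so the electron-rich rings are not chlorinated, and esters and benzyl ethers are untouched at pH 4.

Step 9
Reactants: 12 4-{[3-acetoxy-4,6-bis(benzyloxy)-2-methylbenzoyl]oxy}-2-(benzyloxy)-6-methylbenzoic acid; 13 4-hydroxy-6-methyl-2H-pyran-2-one
Product: 15 6-methyl-2-oxo-2H-pyran-4-yl 4-{[3-acetoxy-4,6-bis(benzyloxy)-2-methylbenzoyl]oxy}-2-(benzyloxy)-6-methylbenzoate, via ring A–B acid chloride 14 (not isolated)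
Conditions: (COCl)2, DMF (cat.), CH2Cl2, 0 °C to rt, evaporate; then 13, Et3N, CH2Cl2, 0 °C; quick filtration through neutral silica
Reagents that add atoms: oxalyl chloride, O=C(Cl)C(Cl)=O (chlorine of 14 only)
Why: O-Acylation of the acidic pyrone enol by an acid chloride with a tertiary amine. With no nucleophilic catalyst and a doubly ortho-substituted aroyl group, acyl migration to pyrone C3 should be slow.

Step 10
Reactants: 16 chloroacetaldehyde dimethyl acetal
Product: 18 methoxyacetylene, via sodium methoxyacetylide 17 (not isolated)
Conditions: NaNH2 (3.2 equiv), liquid NH3, −33 °C; then sat. aq. NaCl, −50 °C; distil into a −78 °C trap and take up in cold THF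
Reagents that add atoms: sodium amide, [Na+].[NH2-] (sodium of 17 only)
Why: Twofold base-induced elimination (first the alkoxy group, then HCl) gives the acetylide, which is protonated on quenching. This is the classical alkoxyacetylene preparation.

Step 11
Reactants: 18 methoxyacetylene; 19 benzyl chloroformate
Product: 21 benzyl 3-methoxyprop-2-ynoate, via lithium methoxyacetylide 20 (not isolated)
Conditions: n-BuLi, THF, −78 °C; cannulate into 19 (1.3 equiv), THF, −78 °C; aq. NH4Cl
Reagents that add atoms: n-butyllithium, [Li]CCCC (lithium of 20 only)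
Why: Deprotonation of the terminal alkyne and C-acylation by the chloroformate. Inverse addition into excess chloroformate at low temperature prevents a second addition to the product ester.

Step 12
Reactants: 15 6-methyl-2-oxo-2H-pyran-4-yl 4-{[3-acetoxy-4,6-bis(benzyloxy)-2-methylbenzoyl]oxy}-2-(benzyloxy)-6-methylbenzoate; 21 benzyl 3-methoxyprop-2-ynoate
Product: 23 benzyl 4-[(4-{[3-acetoxy-4,6-bis(benzyloxy)-2-methylbenzoyl]oxy}-2-(benzyloxy)-6-methylbenzoyl)oxy]-2-methoxy-6-methylbenzoate, via bicyclic lactone adduct 22 (not isolated)
Conditions: 21 (4 equiv), o-xylene (1 M in 15), BHT (trace), sealed tube, 140 °C, argon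
Reagents that add atoms: none
Why: Proposed new method: the pyrone diene C3=C4–C5=C6 of 15 should add alkyne 21 in a thermal [4+2] cycloaddition, and the bridged lactone 22 should then expel carbon dioxide in an irreversible retro-[4+2] step that leaves the benzene ring; the closest known reaction type is the Diels–Alder/decarboxylation sequence of 2-pyrones with electron-poor alkynes such as propiolates and acetylenedicarboxylates, which has not been shown with a 3-alkoxypropiolate. Ring C, a six-membered carbocycle, is closed by the intermolecular cycloaddition itself, which makes both new bonds (C2–C3 and C1–C6 of ring C), and no tethered cyclisation is involved. The step must join pyrone C3 to the methoxy-bearing alkyne carbon and pyrone C6 to the ester-bearing carbon. Matched polarisation should secure this: C3 is the nucleophilic α-carbon of the vinylogous ester O–C4=C3–C2=O and C6 the electrophilic oxygen-bearing terminus, while in 21 the methoxy carbon is the electrophilic β-position of the ynoate and the ester carbon the nucleophilic end of the ynol ether, so a concerted asynchronous path and a stepwise zwitterionic path lead to the same regioisomer. No stereocentre is set, because the two bridgehead centres of racemic 22 vanish with the lactone bridge. The methyl ynol ether has no β-hydrogen and cannot fragment to a ketene by retro-ene reaction at this temperature, and the doubly ortho-substituted aroyl group of 15 slows thermal acyl migration to pyrone C3. The untested point is the rate, since the donor-substituted alkyne is a weak dienophile, and excess 21 at high concentration is used to compensate.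

Step 13
Reactants: 23 benzyl 4-[(4-{[3-acetoxy-4,6-bis(benzyloxy)-2-methylbenzoyl]oxy}-2-(benzyloxy)-6-methylbenzoyl)oxy]-2-methoxy-6-methylbenzoate
Product: 24 4-[(4-{[3-acetoxy-4,6-dihydroxy-2-methylbenzoyl]oxy}-2-hydroxy-6-methylbenzoyl)oxy]-2-methoxy-6-methylbenzoic acid
Conditions: H2 (1 atm), 10% Pd/C, EtOAc/THF, rt
Reagents that add atoms: none
Why: Hydrogenolysis removes the three benzyl ethers and the benzyl ester under neutral conditions. The aryl methyl ether, the aryl acetate and both aryl ester links are stable to it.

Step 14
Reactants: 24 4-[(4-{[3-acetoxy-4,6-dihydroxy-2-methylbenzoyl]oxy}-2-hydroxy-6-methylbenzoyl)oxy]-2-methoxy-6-methylbenzoic acid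
Product: 25 4-[(4-{[3-acetoxy-4,6-dihydroxy-2-methylbenzoyl]oxy}-2-hydroxy-6-methylbenzoyl)oxy]-2-hydroxy-6-methylbenzoic acid (the target)
Conditions: BCl3 (1 M in CH2Cl2, 8 equiv), CH2Cl2, −78 to 0 °C; then ice-water/THF
Reagents that add atoms: none
Why: Chelation-directed O-demethylation: boron binds the carboxyl group and the ortho methoxy oxygen in a six-membered chelate, and chloride removes the methyl group. No other alkyl ether is left, and esters are not cleaved by BCl3 at or below 0 °C.

## Compound list

1 | methyl orsellinate (methyl 2,4-dihydroxy-6-methylbenzoate) | COC(=O)c1c(C)cc(O)cc1O | starting material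
2 | methyl 2,4-bis(benzyloxy)-6-methylbenzoate | COC(=O)c1c(C)cc(OCc2ccccc2)cc1OCc1ccccc1 | intermediate
3 | methyl 4,6-bis(benzyloxy)-3-bromo-2-methylbenzoate | COC(=O)c1c(C)c(Br)c(OCc2ccccc2)cc1OCc1ccccc1 | intermediate
4 | methyl 4,6-bis(benzyloxy)-2-methyl-3-(4,4,5,5-tetramethyl-1,3,2-dioxaborolan-2-yl)benzoate | COC(=O)c1c(C)c(B2OC(C)(C)C(C)(C)O2)c(OCc2ccccc2)cc1OCc1ccccc1 | intermediate (not isolated)
5 | methyl 4,6-bis(benzyloxy)-3-hydroxy-2-methylbenzoate | COC(=O)c1c(C)c(O)c(OCc2ccccc2)cc1OCc1ccccc1 | intermediate
6 | 4,6-bis(benzyloxy)-3-hydroxy-2-methylbenzoic acid | OC(=O)c1c(C)c(O)c(OCc2ccccc2)cc1OCc1ccccc1 | intermediate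
7 | 3-acetoxy-4,6-bis(benzyloxy)-2-methylbenzoic acid (ring A acid) | CC(=O)Oc1c(OCc2ccccc2)cc(OCc2ccccc2)c(C(=O)O)c1C | intermediate
8 | 2,4-dihydroxy-6-methylbenzaldehyde | Cc1cc(O)cc(O)c1C=O | starting material
9 | 3-acetoxy-4,6-bis(benzyloxy)-2-methylbenzoyl chloride | CC(=O)Oc1c(OCc2ccccc2)cc(OCc2ccccc2)c(C(Cl)=O)c1C | intermediate (not isolated)
10 | 4-formyl-3-hydroxy-5-methylphenyl 3-acetoxy-4,6-bis(benzyloxy)-2-methylbenzoate | CC(=O)Oc1c(OCc2ccccc2)cc(OCc2ccccc2)c(C(=O)Oc2cc(C)c(C=O)c(O)c2)c1C | intermediate
11 | 3-(benzyloxy)-4-formyl-5-methylphenyl 3-acetoxy-4,6-bis(benzyloxy)-2-methylbenzoate | CC(=O)Oc1c(OCc2ccccc2)cc(OCc2ccccc2)c(C(=O)Oc2cc(C)c(C=O)c(OCc3ccccc3)c2)c1C | intermediate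
12 | 4-{[3-acetoxy-4,6-bis(benzyloxy)-2-methylbenzoyl]oxy}-2-(benzyloxy)-6-methylbenzoic acid (ring A–B acid) | CC(=O)Oc1c(OCc2ccccc2)cc(OCc2ccccc2)c(C(=O)Oc2cc(C)c(C(=O)O)c(OCc3ccccc3)c2)c1C | intermediate
13 | 4-hydroxy-6-methyl-2H-pyran-2-one | Cc1cc(O)cc(=O)o1 | starting material
14 | 4-{[3-acetoxy-4,6-bis(benzyloxy)-2-methylbenzoyl]oxy}-2-(benzyloxy)-6-methylbenzoyl chloride | CC(=O)Oc1c(OCc2ccccc2)cc(OCc2ccccc2)c(C(=O)Oc2cc(C)c(C(Cl)=O)c(OCc3ccccc3)c2)c1C | intermediate (not isolated)
15 | 6-methyl-2-oxo-2H-pyran-4-yl 4-{[3-acetoxy-4,6-bis(benzyloxy)-2-methylbenzoyl]oxy}-2-(benzyloxy)-6-methylbenzoate | Cc1cc(OC(=O)c2c(C)cc(OC(=O)c3c(C)c(OC(C)=O)c(OCc4ccccc4)cc3OCc3ccccc3)cc2OCc2ccccc2)cc(=O)o1 | intermediate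
16 | chloroacetaldehyde dimethyl acetal (2-chloro-1,1-dimethoxyethane) | COC(CCl)OC | starting material
17 | sodium methoxyacetylide | COC#C[Na] | intermediate (not isolated)
18 | methoxyacetylene (methoxyethyne) | COC#C | intermediate
19 | benzyl chloroformate | O=C(Cl)OCc1ccccc1 | starting material
20 | lithium methoxyacetylide | COC#C[Li] | intermediate (not isolated)
21 | benzyl 3-methoxyprop-2-ynoate | COC#CC(=O)OCc1ccccc1 | intermediate
22 | benzyl 8-[(4-{[3-acetoxy-4,6-bis(benzyloxy)-2-methylbenzoyl]oxy}-2-(benzyloxy)-6-methylbenzoyl)oxy]-5-methoxy-1-methyl-3-oxo-2-oxabicyclo[2.2.2]octa-5,7-diene-6-carboxylate (racemic) | CC12OC(=O)C(C(OC(=O)c3c(C)cc(OC(=O)c4c(C)c(OC(C)=O)c(OCc5ccccc5)cc4OCc4ccccc4)cc3OCc3ccccc3)=C1)C(OC)=C2C(=O)OCc1ccccc1 | intermediate (not isolated)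
23 | benzyl 4-[(4-{[3-acetoxy-4,6-bis(benzyloxy)-2-methylbenzoyl]oxy}-2-(benzyloxy)-6-methylbenzoyl)oxy]-2-methoxy-6-methylbenzoate | CC(=O)Oc1c(OCc2ccccc2)cc(OCc2ccccc2)c(C(=O)Oc2cc(C)c(C(=O)Oc3cc(C)c(C(=O)OCc4ccccc4)c(OC)c3)c(OCc3ccccc3)c2)c1C | intermediate
24 | 4-[(4-{[3-acetoxy-4,6-dihydroxy-2-methylbenzoyl]oxy}-2-hydroxy-6-methylbenzoyl)oxy]-2-methoxy-6-methylbenzoic acid | CC(=O)Oc1c(O)cc(O)c(C(=O)Oc2cc(C)c(C(=O)Oc3cc(C)c(C(=O)O)c(OC)c3)c(O)c2)c1C | intermediate
25 | 4-[(4-{[3-acetoxy-4,6-dihydroxy-2-methylbenzoyl]oxy}-2-hydroxy-6-methylbenzoyl)oxy]-2-hydroxy-6-methylbenzoic acid (CNP0154030.0) | CC(=O)Oc1c(O)cc(O)c(C(=O)Oc2cc(C)c(C(=O)Oc3cc(C)c(C(=O)O)c(O)c3)c(O)c2)c1C | target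

## Step count and least certain steps

Total step count: 14. Longest linear sequence: 12 steps (steps 1 to 9, then 12, 13 and 14). The alkyne branch (steps 10 and 11) joins at step 12.

**Step 12 (key step, proposed new method).** Both partners are push–pull systems, so the cycloaddition may be too slow. Thermal acyl migration within 15, or self-condensation of 21, could then consume the material first, and part of the addition could go with the reversed orientation. Fallback by known chemistry: the route sets out from acid 12, again as chloride 14. Benzyl 2,4-dihydroxy-6-methylbenzoate F1 is made from commercial orsellinic acid with BnBr and KHCO3 in DMF. It is acylated with 14 (Et3N, CH2Cl2, 0 °C) at its free C4 hydroxyl, the C2 hydroxyl being hydrogen-bonded to the ester. This gives the protected tridepside with a free ring C C2 hydroxyl, F2. Hydrogenolysis (H2, Pd/C) removes its three benzyl ethers and the benzyl ester and comes back to the route at target 25.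

**Step 9.** Pyrone ester 15 is a vinylogous mixed anhydride. It may hydrolyse during isolation or transfer its acyl group to pyrone C3, and the hindered chloride 14 may acylate the weakly nucleophilic enolate only slowly. The fallback changes the order of events and sets out from pyrone 13. Silylation (triisopropylsilyl chloride, Et3N) gives 6-methyl-4-(triisopropylsilyloxy)-2H-pyran-2-one F3, a more electron-rich diene. Heating F3 with 21 gives, through the bicyclic lactone adduct F4, benzyl 2-methoxy-6-methyl-4-(triisopropylsilyloxy)benzoate F5. Desilylation (Bu4NF buffered with AcOH) gives benzyl 4-hydroxy-2-methoxy-6-methylbenzoate F6, which is acylated with chloride 14 and comes back to the route at 23. This fallback keeps the same cycloaddition, but on a small and robust diene.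

**Step 14.** The polyphenolic acid 24 may aggregate as boron phenoxides and dissolve poorly, so demethylation may stop short. Longer exposure risks cleavage of a chelated depside ester or loss of the acetate. The fallback reverses the order and sets out from 23. BCl3 with pentamethylbenzene as cation scavenger at −78 °C acts on the soluble, fully protected compound. It removes the chelated methyl ether and the benzyl ethers and gives the benzyl ester of the target, F7. Hydrogenolysis of F7 (H2, Pd/C) comes back to the route at 25.

**Step 7.** The hydrogen-bonded phenol of 10 may react slowly in the Mitsunobu reaction, and the product may be hard to free from phosphine oxide and hydrazide. The fallback sets out from aldehyde 8 and prepares the ring B piece with its benzyl ether in place. Selective protection of the free C4 hydroxyl (chloromethyl methyl ether, i-Pr2NEt) gives 2-hydroxy-4-(methoxymethoxy)-6-methylbenzaldehyde F8. Benzylation (BnBr, K2CO3, DMF) gives 2-(benzyloxy)-4-(methoxymethoxy)-6-methylbenzaldehyde F9. Acid cleavage of the acetal (HCl, THF/H2O) gives 2-(benzyloxy)-4-hydroxy-6-methylbenzaldehyde F10. Acylation of F10 with chloride 9 comes back to the route at 11.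

**Step 3.** Oxidative addition and transmetalation at a bromide flanked by a methyl and a benzyloxy group may be slow, so that reductive loss of bromine competes. The fallback avoids the halide and sets out from 2. Rieche formylation (dichloromethyl methyl ether, AgOTf, CH2Cl2, −78 °C) at the same C5 position gives methyl 4,6-bis(benzyloxy)-3-formyl-2-methylbenzoate F11. Baeyer–Villiger oxidation (mCPBA, CH2Cl2) gives the aryl formate, methyl 4,6-bis(benzyloxy)-3-(formyloxy)-2-methylbenzoate F12. Methanolysis (KHCO3, MeOH) comes back to the route at 5.

## Further compounds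

F1 | step 12 | benzyl 2,4-dihydroxy-6-methylbenzoate (benzyl orsellinate) | Cc1cc(O)cc(O)c1C(=O)OCc1ccccc1
F2 | step 12 | benzyl 4-[(4-{[3-acetoxy-4,6-bis(benzyloxy)-2-methylbenzoyl]oxy}-2-(benzyloxy)-6-methylbenzoyl)oxy]-2-hydroxy-6-methylbenzoate | CC(=O)Oc1c(OCc2ccccc2)cc(OCc2ccccc2)c(C(=O)Oc2cc(C)c(C(=O)Oc3cc(C)c(C(=O)OCc4ccccc4)c(O)c3)c(OCc3ccccc3)c2)c1C
F3 | step 9 | 6-methyl-4-(triisopropylsilyloxy)-2H-pyran-2-one | Cc1cc(O[Si](C(C)C)(C(C)C)C(C)C)cc(=O)o1
F4 | step 9 | benzyl 5-methoxy-1-methyl-3-oxo-8-(triisopropylsilyloxy)-2-oxabicyclo[2.2.2]octa-5,7-diene-6-carboxylate (racemic, not isolated) | CC12OC(=O)C(C(O[Si](C(C)C)(C(C)C)C(C)C)=C1)C(OC)=C2C(=O)OCc1ccccc1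
F5 | step 9 | benzyl 2-methoxy-6-methyl-4-(triisopropylsilyloxy)benzoate | COc1cc(O[Si](C(C)C)(C(C)C)C(C)C)cc(C)c1C(=O)OCc1ccccc1
F6 | step 9 | benzyl 4-hydroxy-2-methoxy-6-methylbenzoate | COc1cc(O)cc(C)c1C(=O)OCc1ccccc1
F7 | step 14 | benzyl 4-[(4-{[3-acetoxy-4,6-dihydroxy-2-methylbenzoyl]oxy}-2-hydroxy-6-methylbenzoyl)oxy]-2-hydroxy-6-methylbenzoate | CC(=O)Oc1c(O)cc(O)c(C(=O)Oc2cc(C)c(C(=O)Oc3cc(C)c(C(=O)OCc4ccccc4)c(O)c3)c(O)c2)c1C
F8 | step 7 | 2-hydroxy-4-(methoxymethoxy)-6-methylbenzaldehyde | COCOc1cc(C)c(C=O)c(O)c1
F9 | step 7 | 2-(benzyloxy)-4-(methoxymethoxy)-6-methylbenzaldehyde | COCOc1cc(C)c(C=O)c(OCc2ccccc2)c1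
F10 | step 7 | 2-(benzyloxy)-4-hydroxy-6-methylbenzaldehyde | Cc1cc(O)cc(OCc2ccccc2)c1C=O
F11 | step 3 | methyl 4,6-bis(benzyloxy)-3-formyl-2-methylbenzoate | COC(=O)c1c(C)c(C=O)c(OCc2ccccc2)cc1OCc1ccccc1
F12 | step 3 | methyl 4,6-bis(benzyloxy)-3-(formyloxy)-2-methylbenzoate | COC(=O)c1c(C)c(OC=O)c(OCc2ccccc2)cc1OCc1ccccc1
A1 | alternative 1 | 3-(benzyloxy)-4-{[3-(benzyloxy)-4-(benzyloxycarbonyl)-5-methylphenoxy]carbonyl}-5-methylphenyl (4E)-5-acetoxy-2-diazo-4-methyl-3-oxopent-4-enoate | CC(=O)O/C=C(\C)C(=O)C(=[N+]=[N-])C(=O)Oc1cc(C)c(C(=O)Oc2cc(C)c(C(=O)OCc3ccccc3)c(OCc3ccccc3)c2)c(OCc2ccccc2)c1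
A2 | alternative 1 | (triisopropylsilyloxy)ethyne | C#CO[Si](C(C)C)(C(C)C)C(C)C
A3 | alternative 1 | tridepside with ring A O2 triisopropylsilylated, C4 hydroxyl free, C5 acetate, rings B and C benzyl-protected | CC(=O)Oc1c(O)cc(O[Si](C(C)C)(C(C)C)C(C)C)c(C(=O)Oc2cc(C)c(C(=O)Oc3cc(C)c(C(=O)OCc4ccccc4)c(OCc4ccccc4)c3)c(OCc3ccccc3)c2)c1C
A4 | alternative 2 | (3Z)-4-methoxy-4-(trimethylsilyloxy)buta-1,3-dien-2-yl 3-acetoxy-4,6-bis(benzyloxy)-2-methylbenzoate | C=C(OC(=O)c1c(C)c(OC(C)=O)c(OCc2ccccc2)cc1OCc1ccccc1)/C=C(/OC)O[Si](C)(C)C
A5 | alternative 2 | benzyl 2-(benzyloxy)-4-(but-2-ynoyloxy)-6-methylbenzoate | CC#CC(=O)Oc1cc(C)c(C(=O)OCc2ccccc2)c(OCc2ccccc2)c1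
A6 | alternative 2 | tridepside with free ring B C2 hydroxyl, otherwise benzyl-protected | CC(=O)Oc1c(OCc2ccccc2)cc(OCc2ccccc2)c(C(=O)Oc2cc(C)c(C(=O)Oc3cc(C)c(C(=O)OCc4ccccc4)c(OCc4ccccc4)c3)c(O)c2)c1C
A7 | alternative 3 | 3-(benzyloxy)-4-{[3-(benzyloxy)-4-(benzyloxycarbonyl)-5-methylphenoxy]carbonyl}-5-methylphenyl 6-acetoxy-3,5,7-trioxooctanoate (racemic at C6) | CC(=O)C(OC(C)=O)C(=O)CC(=O)CC(=O)Oc1cc(C)c(C(=O)Oc2cc(C)c(C(=O)OCc3ccccc3)c(OCc3ccccc3)c2)c(OCc2ccccc2)c1
A8 | alternative 3 | tridepside with ring A complete and unprotected, rings B and C benzyl-protected | CC(=O)Oc1c(O)cc(O)c(C(=O)Oc2cc(C)c(C(=O)Oc3cc(C)c(C(=O)OCc4ccccc4)c(OCc4ccccc4)c3)c(OCc3ccccc3)c2)c1C
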